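A direct plan would annulate a five-carbon diene onto 4-allyl-2-methoxyphenol A1 to give 6-allyl-8-methoxy-2,2-dimethylchroman A2, exchange the methyl ether for a prenyl ether to reach 6-allyl-2,2-dimethyl-8-(prenyloxy)chroman A3, join A3 by hydroboration and B-alkyl Suzuki coupling to 2-bromo-5-(prenyloxy)phenol A4, and end with a double aromatic Claisen rearrangement of the bis(prenyl ether) A5 at about 200 °C.
Its weakest steps would be the ring-B Claisen shift, which would have to carry the prenyl group from O8 past C7 to C5 although the C7 dienone bears a hydrogen and would simply enolise; the ring-A Claisen shift, which would have no control between its two ortho carbons; and the mono-O-prenylation leading to A4 together with the demethylation/re-prenylation pair leading to A3, which would add steps and selectivity problems without adding complexity.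

The route disconnects the pyran ring last and across three bonds, C4a–C4, C3–C4 and O1–C2: on an alkene-free 1,3-diarylpropane, the one free phenol of ring B, formaldehyde and isobutene are merged through an ortho-quinone methide hetero-Diels–Alder reaction. It exploits that O1 of ring B has a single open ortho carbon (C4a), lying between the hydroxyl and the C5 bromine that 6-bromovanillin brings along with the C6 chain carbon and the C8 oxygen. Both five-carbon side chains then enter by regiodivergent cross-coupling at halogens (iodide on ring A, bromide at C5), so no Claisen rearrangement, no resorcinol mono-prenylation and no methyl-to-prenyl ether exchange remain.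

Key step: step 3

Remark: 2-bromo-4-hydroxy-5-methoxybenzaldehyde (6-bromovanillin) and prenylzinc bromide (THF solution) are assumed to be purchasable; the former is otherwise reached from vanillin acetate by bromination para to the methoxy group and deacetylation, the latter from prenyl bromide and zinc.

Step 1
Reactants: 1 2-bromo-4-hydroxy-5-methoxybenzaldehyde (6-bromovanillin); 2 1-(2,4-dimethoxyphenyl)ethanone
Product: 3 (E)-3-(2-bromo-4-hydroxy-5-methoxyphenyl)-1-(2,4-dimethoxyphenyl)prop-2-en-1-one
Conditions: HCl (g, sat.), EtOH, 0 °C to rt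
Reagents that add atoms: none
Why: Acid-catalysed Claisen–Schmidt (crossed aldol) condensation, in which the enol of 2 should add to the protonated aldehyde of 1 (under acid the para-hydroxyl is not a deactivating phenoxide) and dehydration should give the conjugated E-enone under thermodynamic control, with the aryl bromide and the methyl ethers untouched.

Step 2
Reactants: 3 (E)-3-(2-bromo-4-hydroxy-5-methoxyphenyl)-1-(2,4-dimethoxyphenyl)prop-2-en-1-one
Product: 6 5-bromo-4-[3-(2,4-dimethoxyphenyl)propyl]-2-methoxyphenol, via saturated ketone 4 (not isolated), via benzylic carbinol 5 (not isolated)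
Conditions: Et3SiH (6 equiv), CF3CO2H, CH2Cl2, 0 °C to rt
Reagents that add atoms: none
Why: Kursanov–Parnes ionic hydrogenation, in which hydride should add to the protonated enone at the carbon benzylic to the para-hydroxyphenyl ring and the 2,4-dimethoxyphenyl ketone 4 should then pass through carbinol 5 and its oxygen-stabilised benzylic cation to the methylene, a sequence that spares the aryl bromide and is possible only because no alkene is yet present.

Step 3 (key step)
Reactants: 6 5-bromo-4-[3-(2,4-dimethoxyphenyl)propyl]-2-methoxyphenol; 7 formaldehyde (used as paraformaldehyde); 8 phenylboronic acid; 9 isobutene (2-methylpropene)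
Product: 12 5-bromo-6-[3-(2,4-dimethoxyphenyl)propyl]-8-methoxy-2,2-dimethylchroman, via benzodioxaborin 10 (not isolated), via ortho-quinone methide 11 (not isolated)
Conditions: 8 (1.1 equiv), 7 (3 equiv), EtCO2H (cat.), PhMe, reflux, Dean–Stark; then 9 (liquefied, ca. 30 equiv), PhMe, sealed steel tube, 190 °C
Reagents that add atoms: formaldehyde (7), C=O; isobutene (9), C=C(C)C; phenylboronic acid (8), OB(O)c1ccccc1 (its PhB unit is held only by 10)
Why: Phenylboronic acid should esterify the only free phenol of 6 and deliver formaldehyde intramolecularly to its single open ortho carbon (between OH and Br), giving dioxaborin 10; on heating, 10 should undergo cycloreversion with loss of the boron unit to the ortho-quinone methide 11, which isobutene traps in an inverse-electron-demand hetero-Diels–Alder reaction. The closest known reaction type is the chroman synthesis from 2-phenyl-4H-1,3,2-benzodioxaborins or salicyl alcohols and 1,1-disubstituted alkenes. The pyran ring is closed by a concerted, asynchronous [4+2] cycloaddition that forms C3–C4 and O1–C2 together (C4a–C4 having been made in the same flask); the CH2 terminus of isobutene bonds to the methide carbon and the oxygen to the carbon that best carries positive charge, which fixes the 2,2-dimethyl pattern. No stereocentre is formed. The step needs site selectivity for C4a and capture of 11 by the alkene rather than by itself: the first is secured because the C8 oxygen is a methyl ether and the para position carries the chain, the second by a large excess of isobutene and by the absence of any other alkene, free phenol or acid-labile group in 6 (ring A is a bis-methyl ether and the C5 bromide is inert at 190 °C).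

Step 4
Reactants: 12 5-bromo-6-[3-(2,4-dimethoxyphenyl)propyl]-8-methoxy-2,2-dimethylchroman
Product: 13 5-bromo-6-[3-(5-iodo-2,4-dimethoxyphenyl)propyl]-8-methoxy-2,2-dimethylchroman
Conditions: NIS (1.05 equiv), CF3CO2H (10 mol %), MeCN, 0 °C to rt, dark
Reagents that add atoms: N-iodosuccinimide, O=C1CCC(=O)N1I
Why: Electrophilic aromatic iodination, which should select the ring-A carbon ortho to one methoxy group and para to the other (the carbon between the two methoxy groups is hindered and ring B offers only the less activated C7–H); the step is placed here because the molecule still holds no alkene.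

Step 5
Reactants: 13 5-bromo-6-[3-(5-iodo-2,4-dimethoxyphenyl)propyl]-8-methoxy-2,2-dimethylchroman; 14 prenylboronic acid pinacol ester
Product: 15 5-bromo-6-{3-[2,4-dimethoxy-5-(2-methylbut-3-en-2-yl)phenyl]propyl}-8-methoxy-2,2-dimethylchroman
Conditions: 14 (1.4 equiv), Pd(OAc)2 (3 mol %), 1,1'-bis(di-tert-butylphosphino)ferrocene (3.5 mol %), K3PO4 (3 M aq., 3 equiv), THF, 40 °C
Reagents that add atoms: prenylboronic acid pinacol ester (14), CC(C)=CCB1OC(C)(C)C(C)(C)O1
Why: γ-Selective allyl–aryl Suzuki–Miyaura coupling of a 3,3-disubstituted allylboronate, in which SE2' transmetalation should place palladium on the tertiary carbon and the bulky electron-rich bisphosphine should force C–C reductive elimination before σ–π–σ isomerisation, giving the 1,1-dimethylallyl group, while oxidative addition should select the aryl iodide over the doubly ortho-substituted C5 bromide; the new quaternary carbon is not a stereocentre.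

Step 6
Reactants: 15 5-bromo-6-{3-[2,4-dimethoxy-5-(2-methylbut-3-en-2-yl)phenyl]propyl}-8-methoxy-2,2-dimethylchroman; 16 prenylzinc bromide (3-methylbut-2-en-1-ylzinc bromide)
Product: 17 6-{3-[2,4-dimethoxy-5-(2-methylbut-3-en-2-yl)phenyl]propyl}-8-methoxy-2,2-dimethyl-5-(3-methylbut-2-en-1-yl)chroman (kazinol D trimethyl ether)
Conditions: 16 (0.5 M in THF, 1.6 equiv), Pd(OAc)2 (3 mol %), CPhos (6 mol %), THF, rt to 50 °C
Reagents that add atoms: prenylzinc bromide (16), CC(C)=CC[Zn]Br
Why: Linear-selective Negishi coupling of an allylzinc halide, in which the CPhos-ligated palladium catalyst should deliver the allyl unit through its unsubstituted CH2 terminus to the hindered C5 bromide, giving the prenyl and not the 1,1-dimethylallyl arene, and the organozinc tolerates the ethers and the hindered vinyl group of 15.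

Step 7
Reactants: 17 kazinol D trimethyl ether
Product: 18 kazinol D
Conditions: MeMgI (12 equiv, Et2O removed), neat melt, 160 °C, Ar; then 1 M HCl, 0 °C
Reagents that add atoms: none
Why: Grignard-fusion O-demethylation, in which methylmagnesium iodide should cleave all three aryl methyl ethers by attack at the methyl carbon and leave magnesium phenoxides, under basic, acid-free conditions in which 2,2-dimethylchroman ethers and isolated alkenes next to resorcinol oxygens are known to persist, so neither side chain should cyclise onto a phenol; the target has no stereocentre.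

## Compound list
1 | 2-bromo-4-hydroxy-5-methoxybenzaldehyde (6-bromovanillin) | O=Cc1cc(OC)c(O)cc1Br | starting material
2 | 1-(2,4-dimethoxyphenyl)ethanone | CC(=O)c1ccc(OC)cc1OC | starting material
3 | (E)-3-(2-bromo-4-hydroxy-5-methoxyphenyl)-1-(2,4-dimethoxyphenyl)prop-2-en-1-one | COc1ccc(C(=O)/C=C/c2cc(OC)c(O)cc2Br)c(OC)c1 | intermediate
4 | 3-(2-bromo-4-hydroxy-5-methoxyphenyl)-1-(2,4-dimethoxyphenyl)propan-1-one | COc1ccc(C(=O)CCc2cc(OC)c(O)cc2Br)c(OC)c1 | intermediate (not isolated)
5 | 3-(2-bromo-4-hydroxy-5-methoxyphenyl)-1-(2,4-dimethoxyphenyl)propan-1-ol (racemic, transient) | COc1ccc(C(O)CCc2cc(OC)c(O)cc2Br)c(OC)c1 | intermediate (not isolated)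
6 | 5-bromo-4-[3-(2,4-dimethoxyphenyl)propyl]-2-methoxyphenol | COc1ccc(CCCc2cc(OC)c(O)cc2Br)c(OC)c1 | intermediate
7 | formaldehyde (used as paraformaldehyde) | C=O | starting material (reagent)
8 | phenylboronic acid | OB(O)c1ccccc1 | starting material (reagent)
9 | isobutene (2-methylpropene) | C=C(C)C | starting material (reagent)
10 | 5-bromo-6-[3-(2,4-dimethoxyphenyl)propyl]-8-methoxy-2-phenyl-4H-1,3,2-benzodioxaborin | COc1ccc(CCCc2cc(OC)c3OB(c4ccccc4)OCc3c2Br)c(OC)c1 | intermediate (not isolated)
11 | 3-bromo-4-[3-(2,4-dimethoxyphenyl)propyl]-6-methoxy-2-methylidenecyclohexa-3,5-dien-1-one (ortho-quinone methide) | COc1ccc(CCCC2=C(Br)C(=C)C(=O)C(OC)=C2)c(OC)c1 | intermediate (not isolated)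
12 | 5-bromo-6-[3-(2,4-dimethoxyphenyl)propyl]-8-methoxy-2,2-dimethylchroman | COc1ccc(CCCc2cc(OC)c3OC(C)(C)CCc3c2Br)c(OC)c1 | intermediate
13 | 5-bromo-6-[3-(5-iodo-2,4-dimethoxyphenyl)propyl]-8-methoxy-2,2-dimethylchroman | COc1cc(OC)c(CCCc2cc(OC)c3OC(C)(C)CCc3c2Br)cc1I | intermediate
14 | prenylboronic acid pinacol ester | CC(C)=CCB1OC(C)(C)C(C)(C)O1 | starting material (reagent)
15 | 5-bromo-6-{3-[2,4-dimethoxy-5-(2-methylbut-3-en-2-yl)phenyl]propyl}-8-methoxy-2,2-dimethylchroman | C=CC(C)(C)c1cc(CCCc2cc(OC)c3OC(C)(C)CCc3c2Br)c(OC)cc1OC | intermediate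
16 | prenylzinc bromide | CC(C)=CC[Zn]Br | starting material (reagent)
17 | 6-{3-[2,4-dimethoxy-5-(2-methylbut-3-en-2-yl)phenyl]propyl}-8-methoxy-2,2-dimethyl-5-(3-methylbut-2-en-1-yl)chroman (kazinol D trimethyl ether) | C=CC(C)(C)c1cc(CCCc2cc(OC)c3OC(C)(C)CCc3c2CC=C(C)C)c(OC)cc1OC | intermediate
18 | kazinol D (achiral) | C=CC(C)(C)c1cc(CCCc2cc(O)c3c(c2CC=C(C)C)CCC(C)(C)O3)c(O)cc1O | target

Total step count: 7. Longest linear sequence: 7 (the route is linear from 1 and 2).

Steps most likely to fail:

Step 3. Thermal cycloreversion of the formaldehyde-derived dioxaborin may be sluggish, and the unsubstituted ortho-quinone methide may oligomerise faster than the weakly nucleophilic gaseous alkene captures it. The fallback sets out from 6 and closes the ring by condensation and electrocyclisation instead of cycloaddition: 6 would be heated with 3-methylbut-2-enal, phenylboronic acid and catalytic propanoic acid in toluene to give 5-bromo-6-[3-(2,4-dimethoxyphenyl)propyl]-8-methoxy-2,2-dimethyl-2H-chromene F1 by oxa-6π ring closure. The C3–C4 double bond of F1, the only alkene in the molecule at this stage, would then be saturated with H2 over RhCl(PPh3)3, which spares the aryl bromide, and the route is rejoined at 12.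

Step 5. Branch selectivity may erode through σ–π–σ isomerisation of the allylpalladium intermediate, and reductive elimination at a carbon flanked by a methoxy group may be slow. The fallback sets out from 13 and builds the quaternary carbon by enolate arylation: isobutyraldehyde would be α-arylated at the aryl iodide (Pd(OAc)2, rac-BINAP, Cs2CO3, dioxane, 80 °C) to give 2-{5-[3-(5-bromo-8-methoxy-2,2-dimethylchroman-6-yl)propyl]-2,4-dimethoxyphenyl}-2-methylpropanal F2. Wittig methylenation of F2 (Ph3P=CH2, THF, 0 °C) would then give the 1,1-dimethylallyl group and rejoin the route at 15.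

Step 7. Cleavage of the second ring-A ether may stall once that ring carries a phenoxide, and the side chains may isomerise during the melt. The fallback sets out from 12, before any alkene is present, and changes the protecting groups. BBr3 (CH2Cl2, −78 to 0 °C) would cleave all three methyl ethers to 4-[3-(5-bromo-8-hydroxy-2,2-dimethylchroman-6-yl)propyl]benzene-1,3-diol F3, and MOMCl with i-Pr2NEt would convert F3 into 5-bromo-6-{3-[2,4-bis(methoxymethoxy)phenyl]propyl}-8-(methoxymethoxy)-2,2-dimethylchroman F4. The chemistry of steps 4 to 6 would then be repeated on this series (the iodination with NIS alone in MeCN, without acid). This would give 5-bromo-6-{3-[5-iodo-2,4-bis(methoxymethoxy)phenyl]propyl}-8-(methoxymethoxy)-2,2-dimethylchroman F5, then 5-bromo-6-{3-[2,4-bis(methoxymethoxy)-5-(2-methylbut-3-en-2-yl)phenyl]propyl}-8-(methoxymethoxy)-2,2-dimethylchroman F6, then kazinol D tris(methoxymethyl) ether F7. Dilute HCl in MeOH at rt would finally release the three phenols of F7 and rejoin the route at 18.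

## Further compounds
F1 | step 3 | 5-bromo-6-[3-(2,4-dimethoxyphenyl)propyl]-8-methoxy-2,2-dimethyl-2H-chromene | COc1ccc(CCCc2cc(OC)c3OC(C)(C)C=Cc3c2Br)c(OC)c1
F2 | step 5 | 2-{5-[3-(5-bromo-8-methoxy-2,2-dimethylchroman-6-yl)propyl]-2,4-dimethoxyphenyl}-2-methylpropanal | O=CC(C)(C)c1cc(CCCc2cc(OC)c3OC(C)(C)CCc3c2Br)c(OC)cc1OC
F3 | step 7 | 4-[3-(5-bromo-8-hydroxy-2,2-dimethylchroman-6-yl)propyl]benzene-1,3-diol | Oc1ccc(CCCc2cc(O)c3OC(C)(C)CCc3c2Br)c(O)c1
F4 | step 7 | 5-bromo-6-{3-[2,4-bis(methoxymethoxy)phenyl]propyl}-8-(methoxymethoxy)-2,2-dimethylchroman | COCOc1ccc(CCCc2cc(OCOC)c3OC(C)(C)CCc3c2Br)c(OCOC)c1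
F5 | step 7 | 5-bromo-6-{3-[5-iodo-2,4-bis(methoxymethoxy)phenyl]propyl}-8-(methoxymethoxy)-2,2-dimethylchroman | COCOc1cc(OCOC)c(CCCc2cc(OCOC)c3OC(C)(C)CCc3c2Br)cc1I
F6 | step 7 | 5-bromo-6-{3-[2,4-bis(methoxymethoxy)-5-(2-methylbut-3-en-2-yl)phenyl]propyl}-8-(methoxymethoxy)-2,2-dimethylchroman | C=CC(C)(C)c1cc(CCCc2cc(OCOC)c3OC(C)(C)CCc3c2Br)c(OCOC)cc1OCOC
F7 | step 7 | kazinol D tris(methoxymethyl) ether | C=CC(C)(C)c1cc(CCCc2cc(OCOC)c3OC(C)(C)CCc3c2CC=C(C)C)c(OCOC)cc1OCOC
A1 | direct plan | 4-allyl-2-methoxyphenol | C=CCc1ccc(O)c(OC)c1
A2 | direct plan | 6-allyl-8-methoxy-2,2-dimethylchroman | C=CCc1cc(OC)c2OC(C)(C)CCc2c1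
A3 | direct plan | 6-allyl-2,2-dimethyl-8-(prenyloxy)chroman | C=CCc1cc(OCC=C(C)C)c2OC(C)(C)CCc2c1
A4 | direct plan | 2-bromo-5-(prenyloxy)phenol | CC(C)=CCOc1ccc(Br)c(O)c1
A5 | direct plan | 2-{3-[2,2-dimethyl-8-(prenyloxy)chroman-6-yl]propyl}-5-(prenyloxy)phenol | CC(C)=CCOc1ccc(CCCc2cc(OCC=C(C)C)c3OC(C)(C)CCc3c2)c(O)c1
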